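**Retrosynthetic overview**

1. Selaginellin A is traced back to a triarylmethanol (global O-demethylation and dehydration unveil the quinone methide), and this to a diaryl ketone plus PhLi. Ring B (the 4-hydroxyphenyl on the central ring A) and ring C (the 4-hydroxyphenyl on the alkyne) are attached to ring A by Suzuki–Miyaura coupling at C–Cl and Sonogashira coupling at C–Br.
2. Ring D (the quinone methide ring) is not bought but built at the 4-hydroxybenzophenone oxidation level. It is cut into two three-carbon pieces: ipso–ortho–meta (a crotonyl chain on the ring-A ketone) and C(O)–meta′–ortho′ (methyl propiolate). A one-pot [3+3] Michael/vinylogous Claisen benzannulation joins them.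
3. Enabling feature: the exocyclic carbon of the quinone methide (the carbon joining ring A, the phenyl ring and ring D) is a latent ketone. As C=O it makes the future ipso carbon of ring D an enolate α-carbon and the future meta carbon its vinylogous γ-carbon, while the para C=O of ring D is a latent ester carbonyl. The dienolate (1,3-dinucleophile) and the ynoate (1,3-dielectrophile) therefore match atom for atom.
4. Order of ring formation: ring A is purchased (2-bromo-4-chlorotoluene, lithiated between the halogens); ring D is made in step 3; rings C and B are coupled on in steps 5 and 6; the phenyl ring is added in step 7; the quinone methide is unveiled in step 8.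

Key step: step 3

Remark: the target has no stereocentre and ring D is symmetric, so no configuration has to be set; the carbinol intermediates are racemic and lose their stereocentres later, and all three phenols are carried as methyl ethers.

**Route**

Step 1
Reactants: 1 2-bromo-4-chlorotoluene; 2 (E)-but-2-enal
Product: 4 (E)-1-(2-bromo-6-chloro-3-methylphenyl)but-2-en-1-ol, via aryllithium 3 (not isolated)
Conditions: LDA (lithium diisopropylamide, commercial solution), THF, −78 °C; then 2, −78 °C; H2O quench
Reagents that add atoms: none
Why: Directed ortho-lithiation removes the most acidic ring hydrogen, the one flanked by bromine and chlorine, without halogen–lithium exchange at −78 °C, and the aryllithium adds 1,2 to the enal to give the racemic allylic alcohol, whose stereocentre is erased in step 2.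

Step 2
Reactants: 4 (E)-1-(2-bromo-6-chloro-3-methylphenyl)but-2-en-1-ol
Product: 5 (E)-1-(2-bromo-6-chloro-3-methylphenyl)but-2-en-1-one
Conditions: Dess–Martin periodinane, CH2Cl2, rt
Reagents that add atoms: none
Why: Dess–Martin oxidation of a secondary allylic and benzylic alcohol under neutral conditions should give the E-enone without touching the aryl halides or moving the double bond.

Step 3
Reactants: 5 (E)-1-(2-bromo-6-chloro-3-methylphenyl)but-2-en-1-one; 6 methyl propiolate
Product: 10 (2-bromo-6-chloro-3-methylphenyl)(4-hydroxyphenyl)methanone, via lithium dienolate 7 (not isolated), via Michael adduct 8 (not isolated), via cyclohexadienone 9 (not isolated)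
Conditions: LDA, THF–DMPU, −78 °C; 6, −78 to 0 °C; then 65 °C; aq. HCl
Reagents that add atoms: none
Why: Proposed new method: LDA in THF–DMPU removes a γ-hydrogen of the crotonyl methyl group (the aryl ketone has no α′-hydrogen) to give the through-conjugated lithium dienolate 7, whose α-carbon, the future ipso carbon of ring D, adds to the β-carbon of methyl propiolate in a Michael reaction, and proton transfer from the now doubly activated α-C–H gives the cross-conjugated trienolate of 8. On warming, the terminal vinyl carbon (the former methyl carbon) attacks the ester carbonyl and expels methoxide, a vinylogous Claisen (Dieckmann-type) acylation that closes ring D in the 6-exo-trig mode (or, seen as a pericyclic event, a disrotatory 6π closure of the ester trienolate), and dienone 9 tautomerises irreversibly to the phenoxide of 10. The closest known reaction types are the consecutive Michael–Claisen [3+3] annulation of ketone enolates with acrylates that gives cyclohexane-1,3-diones and the Michael addition–lactonisation of ketone enolates with propiolates that gives 2-pyranones; new here is that the acylated carbon is the vinylogous γ-carbon, so that the ring is formed at the arene oxidation level. No stereocentre is created, and the geometry of the enoate in 8 is irrelevant because its delocalised anion equilibrates E and Z. The step needs α- rather than γ-attack of the dienolate (γ-attack would end in the 2-hydroxy isomer) and C- rather than O-acylation: the first rests on the kinetic α-preference of lithium dienolates towards an irreversibly reacting acceptor at −78 °C, the second on the fact that the O-acylation product, a 2-pyranone, is reopened by the methoxide set free whereas C-acylation is made irreversible by aromatisation. The two ortho halogens of ring A help by shielding the ketone carbon from 1,2-attack and from the four-ring closure that diverts ordinary enolate–propiolate adducts.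

Step 4
Reactants: 10 (2-bromo-6-chloro-3-methylphenyl)(4-hydroxyphenyl)methanone
Product: 11 (2-bromo-6-chloro-3-methylphenyl)(4-methoxyphenyl)methanone
Conditions: MeI, K2CO3, DMF, rt
Reagents that add atoms: methyl iodide, CI
Why: Williamson ether synthesis on the acidic 4-acylphenol masks the phenoxide, which would otherwise deactivate the ketone towards PhLi in step 7.

Step 5
Reactants: 11 (2-bromo-6-chloro-3-methylphenyl)(4-methoxyphenyl)methanone; 12 1-ethynyl-4-methoxybenzene
Product: 13 {6-chloro-2-[(4-methoxyphenyl)ethynyl]-3-methylphenyl}(4-methoxyphenyl)methanone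
Conditions: Pd(PPh3)4 (cat.), CuI (cat.), Cs2CO3, DMF, 80 °C
Reagents that add atoms: none
Why: In this Sonogashira coupling, oxidative addition of zerovalent palladium should occur at the C–Br bond (activated by the ortho ketone) much faster than at the C–Cl bond, so the alkyne enters only next to the methyl group.

Step 6
Reactants: 13 {6-chloro-2-[(4-methoxyphenyl)ethynyl]-3-methylphenyl}(4-methoxyphenyl)methanone; 14 (4-methoxyphenyl)boronic acid
Product: 15 {4'-methoxy-3-[(4-methoxyphenyl)ethynyl]-4-methylbiphenyl-2-yl}(4-methoxyphenyl)methanone
Conditions: Pd(OAc)2 (cat.), SPhos (cat.), K3PO4, toluene–H2O, 100 °C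
Reagents that add atoms: none
Why: Suzuki–Miyaura coupling of an aryl chloride activated by the ortho carbonyl group should proceed with the bulky, electron-rich SPhos ligand, which is suited to hindered chlorides, while the internal alkyne and the ketone stay inert.

Step 7
Reactants: 15 {4'-methoxy-3-[(4-methoxyphenyl)ethynyl]-4-methylbiphenyl-2-yl}(4-methoxyphenyl)methanone; 16 phenyllithium
Product: 17 {4'-methoxy-3-[(4-methoxyphenyl)ethynyl]-4-methylbiphenyl-2-yl}(4-methoxyphenyl)(phenyl)methanol
Conditions: PhLi, THF, −78 to 0 °C; H2O quench
Reagents that add atoms: none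
Why: 1,2-Addition of a small, hard organolithium to a non-enolisable diaryl ketone should give the racemic triarylmethanol even though the carbonyl is flanked by two ortho substituents, and the stereocentre disappears in step 8; the alkoxide is kept cold so that it does not add to the ortho alkyne.

Step 8
Reactants: 17 {4'-methoxy-3-[(4-methoxyphenyl)ethynyl]-4-methylbiphenyl-2-yl}(4-methoxyphenyl)(phenyl)methanol
Product: 18 selaginellin A
Conditions: BBr3, CH2Cl2, −78 °C to rt; aq. NaHCO3
Reagents that add atoms: none
Why: BBr3 ether cleavage removes the three O-methyl groups while the tertiary alcohol ionises to a 4-methoxytrityl-type cation, whose O-demethylation (or loss of water from the 4-hydroxyphenyl carbinol on work-up) gives the quinone methide, a global deprotection–dehydration.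

**Compound list**

1 | 2-bromo-4-chlorotoluene (2-bromo-4-chloro-1-methylbenzene) | Cc1ccc(Cl)cc1Br | starting material
2 | (E)-but-2-enal (crotonaldehyde) | C/C=C/C=O | starting material
3 | (2-bromo-6-chloro-3-methylphenyl)lithium | [Li]c1c(Cl)ccc(C)c1Br | intermediate (not isolated)
4 | (E)-1-(2-bromo-6-chloro-3-methylphenyl)but-2-en-1-ol, racemic | C/C=C/C(O)c1c(Cl)ccc(C)c1Br | intermediate
5 | (E)-1-(2-bromo-6-chloro-3-methylphenyl)but-2-en-1-one | C/C=C/C(=O)c1c(Cl)ccc(C)c1Br | intermediate
6 | methyl propiolate (methyl prop-2-ynoate) | COC(=O)C#C | starting material
7 | lithium 1-(2-bromo-6-chloro-3-methylphenyl)buta-1,3-dien-1-olate, enolate geometry not defined | [Li]OC(=CC=C)c1c(Cl)ccc(C)c1Br | intermediate (not isolated)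
8 | methyl (2Z)-4-(2-bromo-6-chloro-3-methylbenzoyl)hexa-2,5-dienoate, racemic, present as its lithium enolate | COC(=O)/C=C\C(C=C)C(=O)c1c(Cl)ccc(C)c1Br | intermediate (not isolated)
9 | 4-(2-bromo-6-chloro-3-methylbenzoyl)cyclohexa-2,4-dien-1-one | O=C1CC=C(C=C1)C(=O)c1c(Cl)ccc(C)c1Br | intermediate (not isolated)
10 | (2-bromo-6-chloro-3-methylphenyl)(4-hydroxyphenyl)methanone | O=C(c1ccc(O)cc1)c1c(Cl)ccc(C)c1Br | intermediate
11 | (2-bromo-6-chloro-3-methylphenyl)(4-methoxyphenyl)methanone | COc1ccc(cc1)C(=O)c1c(Cl)ccc(C)c1Br | intermediate
12 | 1-ethynyl-4-methoxybenzene (4-ethynylanisole) | COc1ccc(cc1)C#C | starting material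
13 | {6-chloro-2-[(4-methoxyphenyl)ethynyl]-3-methylphenyl}(4-methoxyphenyl)methanone | COc1ccc(cc1)C(=O)c1c(Cl)ccc(C)c1C#Cc1ccc(OC)cc1 | intermediate
14 | (4-methoxyphenyl)boronic acid | COc1ccc(cc1)B(O)O | starting material
15 | {4'-methoxy-3-[(4-methoxyphenyl)ethynyl]-4-methylbiphenyl-2-yl}(4-methoxyphenyl)methanone | COc1ccc(cc1)C(=O)c1c(-c2ccc(OC)cc2)ccc(C)c1C#Cc1ccc(OC)cc1 | intermediate
16 | phenyllithium | [Li]c1ccccc1 | starting material
17 | {4'-methoxy-3-[(4-methoxyphenyl)ethynyl]-4-methylbiphenyl-2-yl}(4-methoxyphenyl)(phenyl)methanol, racemic | COc1ccc(cc1)C(O)(c1ccccc1)c1c(-c2ccc(OC)cc2)ccc(C)c1C#Cc1ccc(OC)cc1 | intermediate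
18 | selaginellin A, 4-[{4'-hydroxy-3-[(4-hydroxyphenyl)ethynyl]-4-methylbiphenyl-2-yl}(phenyl)methylidene]cyclohexa-2,5-dien-1-one | Cc1ccc(-c2ccc(O)cc2)c(C(=C2C=CC(=O)C=C2)c2ccccc2)c1C#Cc1ccc(O)cc1 | target

**Step count**

Total step count: 8. Longest linear sequence: 8 steps (from 1 to 18).

**Steps most likely to fail**

1. Step 3 (proposed new method). Three processes could defeat it:
   - proton transfer from the acidic alkyne C–H of methyl propiolate to the dienolate instead of conjugate addition;
   - γ- instead of α-attack of the dienolate in the Michael step;
   - arrest at the O-acylated 2-pyranone instead of C-acylation and aromatisation.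

   Fallback with known chemistry: it sets out from 1. Lithiation with LDA exactly as in step 1 (aryllithium 3) and quenching with commercial 4-methoxybenzaldehyde should give (2-bromo-6-chloro-3-methylphenyl)(4-methoxyphenyl)methanol F1. Dess–Martin oxidation of this alcohol gives 11, where the route is rejoined. Ring D is then purchased instead of built.

2. Step 7. Steric shielding of the carbonyl by the ortho aryl and ortho alkynyl groups could suppress 1,2-addition or divert PhLi to conjugate addition into an aryl ring.

   Fallback: the order of events is changed so that the addition takes place on a less hindered ketone. It sets out from 13, whose carbonyl is flanked only by chlorine and the linear alkyne. PhLi (THF, −78 to 0 °C) should give {6-chloro-2-[(4-methoxyphenyl)ethynyl]-3-methylphenyl}(4-methoxyphenyl)(phenyl)methanol F2. Suzuki–Miyaura coupling of its C–Cl bond with 14 then follows (Pd(OAc)2, SPhos, K3PO4, THF–H2O, kept at or below 60 °C so that the free carbinol does not add to the alkyne). This comes back to the route at 17.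

3. Step 8. The triaryl cation generated under a strong Lewis acid could undergo Friedel–Crafts closure onto ring B (giving a 9,9-diarylfluorene) or be trapped at the neighbouring alkyne before the quinone methide is released.

   Fallback: deprotection and cation formation are separated. It sets out from 15. BBr3 (CH2Cl2, −78 °C to rt) at the ketone stage, where no carbocation can form, should give (4-hydroxyphenyl){4'-hydroxy-3-[(4-hydroxyphenyl)ethynyl]-4-methylbiphenyl-2-yl}methanone F3. Excess PhLi (THF, 0 °C to rt) is then added to its tris-phenoxide, giving 4-[hydroxy{4'-hydroxy-3-[(4-hydroxyphenyl)ethynyl]-4-methylbiphenyl-2-yl}(phenyl)methyl]phenol F4 (not isolated). This loses water on work-up with aqueous acetic acid and comes back to the route at 18.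

**Further compounds**

F1 | step 3 | (2-bromo-6-chloro-3-methylphenyl)(4-methoxyphenyl)methanol, racemic | COc1ccc(cc1)C(O)c1c(Cl)ccc(C)c1Br
F2 | step 7 | {6-chloro-2-[(4-methoxyphenyl)ethynyl]-3-methylphenyl}(4-methoxyphenyl)(phenyl)methanol, racemic | COc1ccc(cc1)C(O)(c1ccccc1)c1c(Cl)ccc(C)c1C#Cc1ccc(OC)cc1
F3 | step 8 | (4-hydroxyphenyl){4'-hydroxy-3-[(4-hydroxyphenyl)ethynyl]-4-methylbiphenyl-2-yl}methanone | Oc1ccc(cc1)C(=O)c1c(-c2ccc(O)cc2)ccc(C)c1C#Cc1ccc(O)cc1
F4 | step 8 | 4-[hydroxy{4'-hydroxy-3-[(4-hydroxyphenyl)ethynyl]-4-methylbiphenyl-2-yl}(phenyl)methyl]phenol, racemic | Oc1ccc(cc1)C(O)(c1ccccc1)c1c(-c2ccc(O)cc2)ccc(C)c1C#Cc1ccc(O)cc1
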